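## Retrosynthetic overview

1. Target 27, numbered as 5-hydroxy-2,6,6,9-tetramethyl-11-oxotricyclo[5.4.0.0(2,8)]undecane-3,4-diyl diangelate, comes from desilylation of 26, itself from bis-angeloylation of diol 23, which arises by cis-dihydroxylation of the C3=C4 bond of tricyclic ketone 22, anti to the C5 silyl ether.
2. Key disconnection: the C9–C10 bond of the cyclohexanone ring (CHMe–CH2C=O) is opened to bromomethyl ketone 21; in the forward sense a 6-endo radical closure forms the third ring and sets C9 and C8.
3. Enabling feature: in the bicyclo[4.1.1]octene 21 the two one-carbon bridges of the cyclobutane hold, 1,3-syn and on the face away from the cycloheptene, the bromoacetyl group (future C1–C11–C10) and an exocyclic (E)-ethylidene (future C8=C9), so the radical carbon C10 sits about 3 Å from C9.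
4. 21 comes from cyclobutanone 16 (Wittig ethylidenation, Tsuji–Wacker oxidation, bromination); 16 from a singlet-oxygen ene reaction on 14; 14 from RCM of the cis-2,4-dialkenyl cyclobutanone 13; 13 from aldol, allylation and cuprate addition on 2-methyl-3-vinylcyclobutanone 7; 7 from an auxiliary-controlled keteniminium–butadiene [2+2] cycloaddition.
5. Ring order: cyclobutane (step 2), cycloheptene (step 7), cyclohexanone (step 13).

Key step: step 13

Remark (assumption): the (2R,5R)-auxiliary is taken to induce the (3S) configuration at the vinyl-bearing carbon of 7; if the sense of induction is the opposite, the (2S,5S)-amine is used and nothing else changes.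

## Route

Step 1
Reactants: 1 propanoyl chloride; 2 (2R,5R)-2,5-dimethylpyrrolidine
Product: 3 1-[(2R,5R)-2,5-dimethylpyrrolidin-1-yl]propan-1-one
Conditions: Et3N, CH2Cl2, 0 °C to rt
Reagents that add atoms: none
Why: N-acylation of the secondary amine by the acid chloride (Schotten–Baumann type) should give the tertiary amide needed for keteniminium formation; no stereocenter is formed.

Step 2
Reactants: 3 1-[(2R,5R)-2,5-dimethylpyrrolidin-1-yl]propan-1-one; 4 buta-1,3-diene
Product: 7 (2S,3S)-3-ethenyl-2-methylcyclobutan-1-one, via keteniminium triflate 5 (not isolated), via cyclobutaniminium triflate 6 (not isolated)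
Conditions: Tf2O, 2,6-di-tert-butyl-4-methylpyridine, ClCH2CH2Cl, −20 °C; 4 (excess), sealed vessel, 40 °C; then aq NaHCO3, CH2Cl2, rt
Reagents that add atoms: water, O
Why: Keteniminium–alkene [2+2] cycloaddition: the iminium carbon should bond to the diene terminus and the α-carbon to the internal carbon, giving the 3-vinylcyclobutaniminium salt, whose vinyl-bearing stereocenter is controlled by the C2-symmetric pyrrolidine auxiliary; hydrolysis releases the ketone (the C-2 methyl epimer is equally usable, since that centre is planarised in step 5).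

Step 3
Reactants: 7 (2S,3S)-3-ethenyl-2-methylcyclobutan-1-one
Product: 8 (2S,3S)-3-ethenyl-4-(2-hydroxypropan-2-yl)-2-methylcyclobutan-1-one
Conditions: LiN(iPr)2, THF, −78 °C; acetone; aq NH4Cl, −78 °C
Reagents that add atoms: acetone, CC(C)=O
Why: Kinetic deprotonation at the CH2 α-carbon and aldol addition to acetone should install the future gem-dimethyl carbon; the new ring stereocenter (expected trans to vinyl) is removed in step 4.

Step 4
Reactants: 8 (2S,3S)-3-ethenyl-4-(2-hydroxypropan-2-yl)-2-methylcyclobutan-1-one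
Product: 10 (2S,3S)-3-ethenyl-2-methyl-4-(propan-2-ylidene)cyclobutan-1-one, via mesylate 9 (not isolated)
Conditions: MsCl, Et3N, CH2Cl2, 0 °C; then DBU, rt
Reagents that add atoms: none
Why: Mesylation and E1cB elimination (aldol dehydration) should give the conjugated exocyclic enone, which blocks this α-carbon and makes the isopropylidene carbon a Michael acceptor, without passing through a cyclobutylcarbinyl cation.

Step 5
Reactants: 10 (2S,3S)-3-ethenyl-2-methyl-4-(propan-2-ylidene)cyclobutan-1-one
Product: 11 (2S,3S)-3-ethenyl-2-methyl-4-(propan-2-ylidene)-2-(prop-2-en-1-yl)cyclobutan-1-one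
Conditions: LiN(iPr)2, THF, −78 °C; allyl bromide, DMPU, −78 to −20 °C
Reagents that add atoms: allyl bromide, C=CCBr
Why: Alkylation of the kinetic cross-conjugated (α') enolate: the allyl group should enter anti to the adjacent vinyl group, setting the quaternary carbon with its methyl cis to vinyl.

Step 6
Reactants: 11 (2S,3S)-3-ethenyl-2-methyl-4-(propan-2-ylidene)-2-(prop-2-en-1-yl)cyclobutan-1-one
Product: 13 (2S,3R,4S)-3-ethenyl-2-methyl-4-(2-methylbut-3-en-2-yl)-2-(prop-2-en-1-yl)cyclobutan-1-one, via trimethylsilyl enol ether 12 (not isolated)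
Conditions: vinylmagnesium bromide, CuBr·SMe2 (cat.), Me3SiCl, THF, −78 to −40 °C; then K2CO3, MeOH, rt
Reagents that add atoms: vinylmagnesium bromide, C=C[Mg]Br
Why: Copper-catalysed, silyl-chloride-assisted conjugate addition should create the gem-dimethyl quaternary carbon; methanolysis of the silyl enol ether under equilibrating conditions should leave the bulky substituent trans to the adjacent vinyl group, that is cis to the allyl group across the carbonyl.

Step 7
Reactants: 13 (2S,3R,4S)-3-ethenyl-2-methyl-4-(2-methylbut-3-en-2-yl)-2-(prop-2-en-1-yl)cyclobutan-1-one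
Product: 14 8-ethenyl-1,5,5-trimethylbicyclo[4.1.1]oct-3-en-7-one (vinyl anti to the four-carbon bridge)
Conditions: second-generation Hoveyda–Grubbs catalyst (cat.), toluene (high dilution), 80 °C
Reagents that add atoms: none
Why: Ring-closing metathesis should join the allyl and the neopentyl vinyl groups, the only pair on the same face of the cyclobutanone (the ring vinyl is trans to both and cannot close a small ring), giving the cycloheptene that bridges the two α-carbons; no new stereocenter.

Step 8
Reactants: 14 8-ethenyl-1,5,5-trimethylbicyclo[4.1.1]oct-3-en-7-one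
Product: 16 8-ethenyl-4-hydroxy-1,5,5-trimethylbicyclo[4.1.1]oct-2-en-7-one (hydroxyl on the face of the carbonyl bridge), via allylic hydroperoxide 15 (not isolated)
Conditions: O2, tetraphenylporphyrin (cat.), visible light, CH2Cl2, 0 °C; then PPh3, rt
Reagents that add atoms: dioxygen, O=O
Why: Schenck ene reaction: only the CH2 next to the methyl-bearing bridgehead has allylic hydrogen, so oxygen should be delivered to the alkene carbon beside the gem-dimethyl carbon with shift of the double bond; attack is expected on the cycloheptene face turned toward the sp2 carbonyl bridge, which has no inward C–H, and this sets the carbinol centre; PPh3 reduces the hydroperoxide.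

Step 9
Reactants: 16 8-ethenyl-4-hydroxy-1,5,5-trimethylbicyclo[4.1.1]oct-2-en-7-one
Product: 17 (7E)-8-ethenyl-7-ethylidene-1,5,5-trimethylbicyclo[4.1.1]oct-2-en-4-ol
Conditions: ethyltriphenylphosphonium bromide, KN(SiMe3)2 (excess), THF, 0 °C to reflux
Reagents that add atoms: ethyltriphenylphosphonium bromide, CC[P+](c1ccccc1)(c1ccccc1)c1ccccc1.[Br-]
Why: Wittig ethylidenation of the non-enolisable, strained cyclobutanone (excess ylide covers the free hydroxyl); the E isomer is expected because the ylide methyl avoids the methyl-bearing bridgehead and lies syn to the bridgehead C–H.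

Step 10
Reactants: 17 (7E)-8-ethenyl-7-ethylidene-1,5,5-trimethylbicyclo[4.1.1]oct-2-en-4-ol
Product: 18 tert-butyl{[(7E)-8-ethenyl-7-ethylidene-1,5,5-trimethylbicyclo[4.1.1]oct-2-en-4-yl]oxy}dimethylsilane
Conditions: tBuMe2SiOTf, 2,6-lutidine, CH2Cl2, −78 to 0 °C
Reagents that add atoms: tert-butyldimethylsilyl trifluoromethanesulfonate, CC(C)(C)[Si](C)(C)OS(=O)(=O)C(F)(F)F
Why: Silylation of the hindered neopentyl allylic alcohol with the silyl triflate masks the hydroxyl that must stay free in the target while the other two oxygens are acylated.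

Step 11
Reactants: 18 tert-butyl{[(7E)-8-ethenyl-7-ethylidene-1,5,5-trimethylbicyclo[4.1.1]oct-2-en-4-yl]oxy}dimethylsilane
Product: 19 1-[(7E)-4-{[tert-butyl(dimethyl)silyl]oxy}-7-ethylidene-1,5,5-trimethylbicyclo[4.1.1]oct-2-en-8-yl]ethan-1-one
Conditions: PdCl2 (cat.), CuCl (co-catalyst), O2 (1 atm), DMF/H2O, rt
Reagents that add atoms: water, O
Why: Tsuji–Wacker oxidation should convert only the terminal vinyl group (Markovnikov) into the methyl ketone; the trisubstituted ethylidene and the cis-disubstituted ring alkene are far less reactive, and the acetyl-bearing centre keeps its configuration.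

Step 12
Reactants: 19 1-[(7E)-4-{[tert-butyl(dimethyl)silyl]oxy}-7-ethylidene-1,5,5-trimethylbicyclo[4.1.1]oct-2-en-8-yl]ethan-1-one
Product: 21 2-bromo-1-[(7E)-4-{[tert-butyl(dimethyl)silyl]oxy}-7-ethylidene-1,5,5-trimethylbicyclo[4.1.1]oct-2-en-8-yl]ethan-1-one, via trimethylsilyl enol ether 20 (not isolated)
Conditions: LiN(SiMe3)2, Me3SiCl, THF, −78 °C; then N-bromosuccinimide, THF, −78 to 0 °C
Reagents that add atoms: N-bromosuccinimide, O=C1CCC(=O)N1Br
Why: Kinetic enolisation occurs on the methyl side (the cyclobutyl methine would give a strained exocyclic enolate), and the silyl enol ether should be brominated far faster than the alkenes, giving the α-bromo ketone regioselectively.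

Step 13
Reactants: 21 2-bromo-1-[(7E)-4-{[tert-butyl(dimethyl)silyl]oxy}-7-ethylidene-1,5,5-trimethylbicyclo[4.1.1]oct-2-en-8-yl]ethan-1-one
Product: 22 5-{[tert-butyl(dimethyl)silyl]oxy}-2,6,6,9-tetramethyltricyclo[5.4.0.0(2,8)]undec-3-en-11-one
Conditions: (Me3Si)3SiH (syringe pump), AIBN (cat.), toluene (0.005 M), 90 °C
Reagents that add atoms: none
Why: The silyl radical abstracts bromine to give the electrophilic α-keto radical at C10, which adds to the CH terminus (C9) of the electron-rich ethylidene; the resulting tertiary cyclobutyl radical at C8 takes hydrogen from the silane. The closest known reaction type is the reductive 6-endo cyclisation of α-carbonyl radicals onto 1,1-disubstituted or trisubstituted alkenes. The cyclohexanone ring is closed in the 6-endo-trig mode, which completes the tricyclic cage. C9 is set by the E geometry of the ethylidene (methyl syn to the bridgehead C–H) together with the only reachable approach of the tethered radical, from the face away from the cycloheptene; C8 is set by the cage, since hydrogen can arrive only at the one open position of the new bridgehead. The step needs 6-endo closure to win over 5-exo closure and over simple reduction: 5-exo attack would hit the fully substituted ring carbon and build a bicyclo[2.1.1]hexanone, while the slow hydrogen donor, high dilution and the 1,3-syn placement of the two groups on the cyclobutane should let the cyclisation compete with reduction.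

Step 14
Reactants: 22 5-{[tert-butyl(dimethyl)silyl]oxy}-2,6,6,9-tetramethyltricyclo[5.4.0.0(2,8)]undec-3-en-11-one
Product: 23 5-{[tert-butyl(dimethyl)silyl]oxy}-3,4-dihydroxy-2,6,6,9-tetramethyltricyclo[5.4.0.0(2,8)]undecan-11-one (3,4-cis-diol, anti to the 5-silyloxy group)
Conditions: OsO4 (cat.), N-methylmorpholine N-oxide, acetone/H2O, rt
Reagents that add atoms: N-methylmorpholine N-oxide, C[N+]1([O-])CCOCC1; water, O
Why: Catalytic osmylation adds both oxygens syn (cis-diol) and should occur on the face opposite the bulky allylic silyl ether, the usual sense for allylic ethers, which sets C3 and C4.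

Step 15
Reactants: 23 5-{[tert-butyl(dimethyl)silyl]oxy}-3,4-dihydroxy-2,6,6,9-tetramethyltricyclo[5.4.0.0(2,8)]undecan-11-one; 24 angelic acid [(2Z)-2-methylbut-2-enoic acid], of which two equivalents are incorporated
Product: 26 5-{[tert-butyl(dimethyl)silyl]oxy}-2,6,6,9-tetramethyl-11-oxotricyclo[5.4.0.0(2,8)]undecane-3,4-diyl bis[(2Z)-2-methylbut-2-enoate], via mixed anhydride 25 (not isolated)
Conditions: 24 (5 equiv), 2,4,6-trichlorobenzoyl chloride (5 equiv), Et3N, toluene, rt; then 23, toluene, 80 °C
Reagents that add atoms: angelic acid (second equivalent of 24), C/C=C(/C)C(=O)O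
Why: Yamaguchi-type esterification through the mixed 2,4,6-trichlorobenzoic anhydride, run without a nucleophilic catalyst, should acylate each of the two secondary hydroxyls with its own molecule of 25 (so that two molecules of 24 end up in 26) while keeping the Z geometry of the angelate; no stereocenter changes.

Step 16
Reactants: 26 5-{[tert-butyl(dimethyl)silyl]oxy}-2,6,6,9-tetramethyl-11-oxotricyclo[5.4.0.0(2,8)]undecane-3,4-diyl bis[(2Z)-2-methylbut-2-enoate]
Product: 27 5-hydroxy-2,6,6,9-tetramethyl-11-oxotricyclo[5.4.0.0(2,8)]undecane-3,4-diyl bis[(2Z)-2-methylbut-2-enoate] (target)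
Conditions: HF·pyridine, pyridine/THF, 0 °C to rt
Reagents that add atoms: none
Why: Fluoride-mediated desilylation under buffered acidic conditions should free the C5 hydroxyl without acyl migration from the neighbouring trans-disposed ester or isomerisation of the angelates.

## Compound list

1 | propanoyl chloride | CCC(=O)Cl | starting material
2 | (2R,5R)-2,5-dimethylpyrrolidine | C[C@@H]1CC[C@@H](C)N1 | starting material
3 | 1-[(2R,5R)-2,5-dimethylpyrrolidin-1-yl]propan-1-one | CCC(=O)N1[C@H](C)CC[C@H]1C | intermediate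
4 | buta-1,3-diene | C=CC=C | starting material
5 | (2R,5R)-2,5-dimethyl-1-(prop-1-en-1-ylidene)pyrrolidin-1-ium triflate (keteniminium salt, not isolated) | CC=C=[N+]1[C@H](C)CC[C@H]1C.[O-]S(=O)(=O)C(F)(F)F | intermediate
6 | (2R,5R)-1-[(2S,3S)-3-ethenyl-2-methylcyclobutylidene]-2,5-dimethylpyrrolidin-1-ium triflate (not isolated) | C[C@@H]1C(=[N+]2[C@H](C)CC[C@H]2C)C[C@H]1C=C.[O-]S(=O)(=O)C(F)(F)F | intermediate
7 | (2S,3S)-3-ethenyl-2-methylcyclobutan-1-one (trans) | C[C@@H]1C(=O)C[C@H]1C=C | intermediate
8 | (2S,3S)-3-ethenyl-4-(2-hydroxypropan-2-yl)-2-methylcyclobutan-1-one (4-substituent trans to vinyl) | C[C@@H]1C(=O)[C@H](C(C)(C)O)[C@H]1C=C | intermediate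
9 | methanesulfonate of 8 (not isolated) | C[C@@H]1C(=O)[C@H](C(C)(C)OS(C)(=O)=O)[C@H]1C=C | intermediate
10 | (2S,3S)-3-ethenyl-2-methyl-4-(propan-2-ylidene)cyclobutan-1-one | C[C@@H]1C(=O)C(=C(C)C)[C@H]1C=C | intermediate
11 | (2S,3S)-3-ethenyl-2-methyl-4-(propan-2-ylidene)-2-(prop-2-en-1-yl)cyclobutan-1-one (methyl cis to vinyl) | C=CC[C@]1(C)C(=O)C(=C(C)C)[C@H]1C=C | intermediate
12 | trimethylsilyl enol ether of 13 (not isolated) | C=CC[C@]1(C)C(O[Si](C)(C)C)=C(C(C)(C)C=C)[C@H]1C=C | intermediate
13 | (2S,3R,4S)-3-ethenyl-2-methyl-4-(2-methylbut-3-en-2-yl)-2-(prop-2-en-1-yl)cyclobutan-1-one (allyl and 4-substituent cis, both trans to vinyl) | C=CC[C@]1(C)C(=O)[C@H](C(C)(C)C=C)[C@H]1C=C | intermediate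
14 | 8-ethenyl-1,5,5-trimethylbicyclo[4.1.1]oct-3-en-7-one (vinyl anti to the four-carbon bridge) | C1C=CC(C)(C)[C@H]2C(=O)[C@]1(C)[C@@H]2C=C | intermediate
15 | 8-ethenyl-4-hydroperoxy-1,5,5-trimethylbicyclo[4.1.1]oct-2-en-7-one (not isolated) | C1[C@@H](OO)C(C)(C)[C@H]2C(=O)[C@](C)([C@@H]2C=C)C=1 | intermediate
16 | 8-ethenyl-4-hydroxy-1,5,5-trimethylbicyclo[4.1.1]oct-2-en-7-one (hydroxyl on the face of the carbonyl bridge) | C1[C@@H](O)C(C)(C)[C@H]2C(=O)[C@](C)([C@@H]2C=C)C=1 | intermediate
17 | (7E)-8-ethenyl-7-ethylidene-1,5,5-trimethylbicyclo[4.1.1]oct-2-en-4-ol | C1[C@@H](O)C(C)(C)[C@H]2/C(=C\C)[C@](C)([C@@H]2C=C)C=1 | intermediate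
18 | tert-butyl{[(7E)-8-ethenyl-7-ethylidene-1,5,5-trimethylbicyclo[4.1.1]oct-2-en-4-yl]oxy}dimethylsilane | C1[C@@H](O[Si](C)(C)C(C)(C)C)C(C)(C)[C@H]2/C(=C\C)[C@](C)([C@@H]2C=C)C=1 | intermediate
19 | 1-[(7E)-4-{[tert-butyl(dimethyl)silyl]oxy}-7-ethylidene-1,5,5-trimethylbicyclo[4.1.1]oct-2-en-8-yl]ethan-1-one (acetyl anti to the four-carbon bridge) | C1[C@@H](O[Si](C)(C)C(C)(C)C)C(C)(C)[C@H]2/C(=C\C)[C@](C)([C@@H]2C(C)=O)C=1 | intermediate
20 | trimethylsilyl enol ether of 19 (methyl side, not isolated) | C1[C@@H](O[Si](C)(C)C(C)(C)C)C(C)(C)[C@H]2/C(=C\C)[C@](C)([C@@H]2C(=C)O[Si](C)(C)C)C=1 | intermediate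
21 | 2-bromo-1-[(7E)-4-{[tert-butyl(dimethyl)silyl]oxy}-7-ethylidene-1,5,5-trimethylbicyclo[4.1.1]oct-2-en-8-yl]ethan-1-one | C1[C@@H](O[Si](C)(C)C(C)(C)C)C(C)(C)[C@H]2/C(=C\C)[C@](C)([C@@H]2C(=O)CBr)C=1 | intermediate
22 | 5-{[tert-butyl(dimethyl)silyl]oxy}-2,6,6,9-tetramethyltricyclo[5.4.0.0(2,8)]undec-3-en-11-one (9-methyl on the side of the C7 bridge, anti to the C2 methyl) | C1[C@@H](O[Si](C)(C)C(C)(C)C)C(C)(C)[C@H]2[C@@H]3[C@H](C)CC(=O)[C@H]2[C@]3(C)C=1 | intermediate
23 | 5-{[tert-butyl(dimethyl)silyl]oxy}-3,4-dihydroxy-2,6,6,9-tetramethyltricyclo[5.4.0.0(2,8)]undecan-11-one (3,4-cis, anti to the 5-silyloxy group) | O[C@@H]1[C@@H](O[Si](C)(C)C(C)(C)C)C(C)(C)[C@H]2[C@@H]3[C@H](C)CC(=O)[C@H]2[C@]3(C)[C@@H]1O | intermediate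
24 | angelic acid, (2Z)-2-methylbut-2-enoic acid | C/C=C(/C)C(=O)O | starting material
25 | (2Z)-2-methylbut-2-enoic 2,4,6-trichlorobenzoic anhydride (not isolated) | C/C=C(/C)C(=O)OC(=O)c1c(Cl)cc(Cl)cc1Cl | intermediate
26 | 5-{[tert-butyl(dimethyl)silyl]oxy}-2,6,6,9-tetramethyl-11-oxotricyclo[5.4.0.0(2,8)]undecane-3,4-diyl bis[(2Z)-2-methylbut-2-enoate] | C/C=C(/C)C(=O)O[C@@H]1[C@@H](O[Si](C)(C)C(C)(C)C)C(C)(C)[C@H]2[C@@H]3[C@H](C)CC(=O)[C@H]2[C@]3(C)[C@@H]1OC(=O)/C(C)=C\C | intermediate
27 | 5-hydroxy-2,6,6,9-tetramethyl-11-oxotricyclo[5.4.0.0(2,8)]undecane-3,4-diyl bis[(2Z)-2-methylbut-2-enoate] | C/C=C(/C)C(=O)O[C@@H]1[C@@H](O)C(C)(C)[C@H]2[C@@H]3[C@H](C)CC(=O)[C@H]2[C@]3(C)[C@@H]1OC(=O)/C(C)=C\C | target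

## Step count and risks

Total step count: 16. Longest linear sequence: 16 steps (1 and 2 to 27).

Steps most likely to fail:

1. Step 13 (key radical closure). Hydrogen transfer to the α-keto radical may outrun the strained 6-endo attack, giving simple reduction back to 19; any loss of control over the ethylidene geometry in step 9 would be copied into the C9 configuration. Fallback (polar closure, setting out from 16 and returning at 22): 16 would be olefinated with methoxymethylenetriphenylphosphorane to the enol ether alcohol F1 and silylated as in step 10 to the enol ether silyl ether F2. Tsuji–Wacker oxidation as in step 11, with hydrolysis of the enol ether in the same acidic aqueous medium, would give the keto aldehyde F3, whose two α-centres can equilibrate. Amine-mediated aldol cyclodehydration (pyrrolidine, AcOH, 4 Å molecular sieves, with removal of water) would close the ring as the bridged enone F4. Me2CuLi with Me3SiCl should then deliver the C9 methyl from the face opposite the methyl-bearing one-carbon bridge, giving 22.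

2. Step 7 (ring-closing metathesis). Closure onto the hindered neopentyl vinyl group may be slower than intermolecular metathesis of the allyl and cyclobutyl vinyl groups, leading to oligomers. Fallback (setting out from 10 and returning at 14): the α'-enolate of 10 would be alkylated with (Z)-3-bromo-1-iodoprop-1-ene, anti to the vinyl group, to give the (Z)-iodoallyl enone F5. Bu3SnH and AIBN in dilute benzene at 80 °C would generate the vinyl radical, which should add in a 7-endo conjugate fashion to the isopropylidene carbon; the resulting α-keto radical takes hydrogen at the bridgehead, giving 14 directly.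

3. Step 8 (singlet-oxygen ene reaction). Oxygen may be delivered with poor facial selectivity, giving a mixture of carbinol epimers. Fallback (setting out from 17 and returning at 17): the epimer mixture would be carried through step 9 and then oxidised with Dess–Martin periodinane to the bicyclic enone F6. Corey–Bakshi–Shibata reduction with (S)-2-methyl-CBS-oxazaborolidine and catecholborane, the quaternary carbon acting as the large group, should return 17 under reagent control.

Further compounds
F1 | step 13 | 8-ethenyl-7-(methoxymethylidene)-1,5,5-trimethylbicyclo[4.1.1]oct-2-en-4-ol | C1[C@@H](O)C(C)(C)[C@H]2C(=COC)[C@](C)([C@@H]2C=C)C=1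
F2 | step 13 | tert-butyl{[8-ethenyl-7-(methoxymethylidene)-1,5,5-trimethylbicyclo[4.1.1]oct-2-en-4-yl]oxy}dimethylsilane | C1[C@@H](O[Si](C)(C)C(C)(C)C)C(C)(C)[C@H]2C(=COC)[C@](C)([C@@H]2C=C)C=1
F3 | step 13 | 8-acetyl-4-{[tert-butyl(dimethyl)silyl]oxy}-1,5,5-trimethylbicyclo[4.1.1]oct-2-ene-7-carbaldehyde (formyl and acetyl both anti to the four-carbon bridge) | C1[C@@H](O[Si](C)(C)C(C)(C)C)C(C)(C)[C@H]2[C@H](C=O)[C@](C)([C@@H]2C(C)=O)C=1
F4 | step 13 | 5-{[tert-butyl(dimethyl)silyl]oxy}-2,6,6-trimethyltricyclo[5.4.0.0(2,8)]undeca-3,9-dien-11-one | C1[C@@H](O[Si](C)(C)C(C)(C)C)C(C)(C)[C@H]2[C@@H]3C=CC(=O)[C@H]2[C@]3(C)C=1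
F5 | step 7 | (2S,3S)-3-ethenyl-2-[(2Z)-3-iodoprop-2-en-1-yl]-2-methyl-4-(propan-2-ylidene)cyclobutan-1-one | I/C=C\C[C@]1(C)C(=O)C(=C(C)C)[C@H]1C=C
F6 | step 8 | (7E)-8-ethenyl-7-ethylidene-1,5,5-trimethylbicyclo[4.1.1]oct-2-en-4-one | C1C(=O)C(C)(C)[C@H]2/C(=C\C)[C@](C)([C@@H]2C=C)C=1
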